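**Retrosynthetic overview**

1. Numbering used below (germacrane): C6 lactone carbinol, C7 ring-fusion CH, C8 carbinol, C9 angeloyloxy carbon, C10(Me)=C1 the Z alkene, C2 carbinol, C3, C4(Me)=C5 the E alkene, C11–C13 the methylene-lactone carbons.
2. The ten-membered carbocycle is formed last, at C7–C8, by an intramolecular indium Barbier allylation of a 3-(bromomethyl)butenolide onto a lactol (C8 aldehyde masked by O2); this sets C7 and C8 from C6 and frees both hydroxyls.
3. Before that, the butenolide (C7=C11) and a dihydropyran acetal (Z C1=C10, temporary O2–C8 tether) are formed together in one double ring-closing metathesis of an acyclic tetraene.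
4. The tetraene is a mixed acetal of a C2–C7 trienol with an (R)-2-angeloyloxy aldehyde acetal (C8–C10), acylated at O6 with 2-(bromomethyl)acrylic acid.
5. The trienol comes from syn-alkoxyallylboration of methacrolein followed by a [2,3]-Wittig shift (chirality C5 to C2, E alkene); C9 comes from a Sharpless kinetic resolution.

Assumption: 2,2-dimethoxyacetaldehyde is bought as the 60 % aqueous solution and dried by extraction and distillation; the oxanyl (THP) acetal carbon and the acetal carbon C8 are carried as epimer mixtures, and the known γ-(methoxymethoxy)allylborane chemistry is taken to extend to the oxanyl ether.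

**Step 1**
Reactants: 1 2-(prop-2-en-1-yloxy)oxane; 2 methacrolein
Product: 5 (3S,4S)-2-methyl-4-(oxan-2-yloxy)hexa-1,5-dien-3-ol, via allyllithium 3 (not isolated), via allylborane 4 (not isolated)
Conditions: 1, sec-butyllithium, THF, −78 °C; (+)-Ipc2BOMe; BF3·OEt2; 2, −78 °C to rt; NaOH, H2O2
Reagents that add atoms: none
Why: Brown-type asymmetric γ-alkoxyallylboration, in which the (Z)-alkoxyallylborane adds through a chair Zimmerman–Traxler transition state, the Z geometry giving the syn C5/C6 pair and the isopinocampheyl groups from (−)-α-pinene selecting the aldehyde face that leads to (3S,4S).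

**Step 2**
Reactants: 5 (3S,4S)-2-methyl-4-(oxan-2-yloxy)hexa-1,5-dien-3-ol; 6 allyl bromide
Product: 7 (3S,4S)-2-methyl-4-(oxan-2-yloxy)-3-(prop-2-en-1-yloxy)hexa-1,5-diene
Conditions: NaH, Bu4NI (cat.), THF/DMF, 0 °C to rt
Reagents that add atoms: none
Why: Williamson etherification of the secondary alkoxide, which touches no stereocentre.

**Step 3**
Reactants: 7 (3S,4S)-2-methyl-4-(oxan-2-yloxy)-3-(prop-2-en-1-yloxy)hexa-1,5-diene
Product: 9 (3S,5E,7S)-5-methyl-7-(oxan-2-yloxy)nona-1,5,8-trien-3-ol, via lithiated ether 8 (not isolated)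
Conditions: n-BuLi (1.3 equiv), THF, −78 to −30 °C; NH4Cl (aq)
Reagents that add atoms: none
Why: [2,3]-Wittig rearrangement, in which the unhindered allyloxy CH2 is deprotonated and the suprafacial shift runs through an envelope transition state with the C6 substituent pseudo-equatorial (E C4=C5) and the vinyl group exo, so the C5 configuration is transferred to C2 (S).

**Step 4**
Reactants: 10 2,2-dimethoxyacetaldehyde; 11 isopropenylmagnesium bromide
Product: 12 rac-1,1-dimethoxy-3-methylbut-3-en-2-ol
Conditions: THF, −78 to 0 °C; NH4Cl (aq)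
Reagents that add atoms: none
Why: Grignard addition to the aldehyde gives the racemic allylic alcohol that carries C8, C9, C10 and C14.

**Step 5**
Reactants: 12 rac-1,1-dimethoxy-3-methylbut-3-en-2-ol
Product: 13 (2R)-1,1-dimethoxy-3-methylbut-3-en-2-ol
Conditions: Ti(OiPr)4 (0.2 equiv), D-(−)-diisopropyl tartrate (0.24 equiv), t-BuOOH (0.6 equiv), 4 Å MS, CH2Cl2, −20 °C
Reagents that add atoms: none
Why: Sharpless kinetic resolution, in which the D-(−)-tartrate catalyst epoxidises the (S)-alcohol fast and leaves the (R)-alcohol (at most 50 %), which fixes C9.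

**Step 6**
Reactants: 13 (2R)-1,1-dimethoxy-3-methylbut-3-en-2-ol; 14 angelic acid
Product: 16 (2R)-1,1-dimethoxy-3-methylbut-3-en-2-yl (2Z)-2-methylbut-2-enoate, via mixed anhydride 15 (not isolated)
Conditions: 14, 2,4,6-trichlorobenzoyl chloride, Et3N, toluene, rt; then 13, 80 °C
Reagents that add atoms: none
Why: Yamaguchi-type esterification through the mixed anhydride without a nucleophilic catalyst, conditions under which the Z (angelate) geometry is kept and C9 is not touched.

**Step 7**
Reactants: 9 (3S,5E,7S)-5-methyl-7-(oxan-2-yloxy)nona-1,5,8-trien-3-ol; 16 (2R)-1,1-dimethoxy-3-methylbut-3-en-2-yl (2Z)-2-methylbut-2-enoate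
Product: 18 (2R)-1-methoxy-3-methyl-1-{[(3S,5E,7S)-5-methyl-7-(oxan-2-yloxy)nona-1,5,8-trien-3-yl]oxy}but-3-en-2-yl (2Z)-2-methylbut-2-enoate, via chloro ether 17 (not isolated)
Conditions: 16, AcCl, ZnBr2 (1 mol %), CH2Cl2, 0 °C to rt, volatiles removed; then 9, Ag2CO3, 4 Å MS, CH2Cl2, rt, dark
Reagents that add atoms: none
Why: acetal-to-α-chloro-ether exchange followed by Koenigs–Knorr-type substitution by alcohol 9 on the acid-scavenging silver salt (which spares the oxanyl ether); the new acetal carbon C8 forms as an epimer mixture that does not matter because C8 later becomes the aldehyde.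

**Step 8**
Reactants: 18 mixed acetal (name as in step 7)
Product: 19 (2R)-1-{[(3S,5E,7S)-7-hydroxy-5-methylnona-1,5,8-trien-3-yl]oxy}-1-methoxy-3-methylbut-3-en-2-yl (2Z)-2-methylbut-2-enoate
Conditions: PPTS (0.1 equiv), MeOH, rt
Reagents that add atoms: none
Why: acid-catalysed transacetalisation removes the oxanyl group, while the mixed acetal at C8 is deactivated by the neighbouring acyloxy group and survives.

**Step 9**
Reactants: 19 alcohol (name as in step 8); 20 2-(bromomethyl)prop-2-enoic acid
Product: 22 (3S,4E,7S)-7-{[(2R)-1-methoxy-3-methyl-2-{[(2Z)-2-methylbut-2-enoyl]oxy}but-3-en-1-yl]oxy}-5-methylnona-1,4,8-trien-3-yl 2-(bromomethyl)prop-2-enoate, via O-acylisourea 21 (not isolated)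
Conditions: DCC, DMAP (5 mol %), CH2Cl2, 0 °C
Reagents that add atoms: none
Why: Steglich esterification of the only free hydroxyl (O6) at low temperature and low DMAP loading, so the allylic bromide is not displaced and C6 is not touched.

**Step 10**
Reactants: 22 tetraene ester (name as in step 9)
Product: 23 (5R)-3-(bromomethyl)-5-{(1E)-3-[(2S,5R)-6-methoxy-4-methyl-5-{[(2Z)-2-methylbut-2-enoyl]oxy}-5,6-dihydro-2H-pyran-2-yl]-2-methylprop-1-en-1-yl}furan-2(5H)-one
Conditions: second-generation Grubbs catalyst (H2IMes)(PCy3)Cl2Ru=CHPh (10 mol %), toluene (5 mM), 70 °C, argon purge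
Reagents that add atoms: none
Why: double ring-closing metathesis, in which each terminal vinyl group closes onto the 1,1-disubstituted alkene five or six atoms away to give the butenolide and the dihydropyran at once; the six-membered ring forces the Z geometry of C1=C10, and closure between the two vinyl groups is excluded because it would put the E C4=C5 alkene in a seven-membered ring.

**Step 11**
Reactants: 23 bis-heterocycle (name as in step 10)
Product: 24 (5R)-3-(bromomethyl)-5-{(1E)-3-[(2S,5R)-6-hydroxy-4-methyl-5-{[(2Z)-2-methylbut-2-enoyl]oxy}-5,6-dihydro-2H-pyran-2-yl]-2-methylprop-1-en-1-yl}furan-2(5H)-one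
Conditions: 1 M HCl (aq)/THF 1:4, 40 °C
Reagents that add atoms: water, SMILES O
Why: acid hydrolysis of a glycoside-type acetal that carries no ring hydroxyls and should therefore cleave about as easily as a 2-deoxyglycoside; acyl migration from O9 is slow under acid and the allylic bromide, butenolide and angelate are acid-stable.

**Step 12**
Reactants: 24 lactol (name as in step 11)
Product: 26 (3aR,4R,5R,6Z,8S,10E,11aR)-4,8-dihydroxy-6,10-dimethyl-3-methylidene-2-oxo-2,3,3a,4,5,8,9,11a-octahydrocyclodeca[b]furan-5-yl (2Z)-2-methylbut-2-enoate, via allylindium aldehyde 25 (not isolated)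
Conditions: In powder (3 equiv), THF/H2O 3:1 (2 mM), 25–40 °C, sonication
Reagents that add atoms: none
Why: Proposed new method: the lactol opens to the C8 aldehyde while In inserts into the allylic C–Br bond, and the E-locked butenolide allylindium adds through C7 in a chair Zimmerman–Traxler array on the butenolide face anti to the C5 side chain, which gives the trans-lactone (C7) and the anti C7/C8 relationship (C8) and moves the double bond to the exocyclic C11=C13 position; the closest known chemistry is the intermolecular In or Zn Barbier allylation of aldehydes and lactols with 3-(bromomethyl)furan-2(5H)-ones and the CrCl2-mediated allylation closure of ten-membered germacrane rings.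

**Compound list**

1 | 2-(prop-2-en-1-yloxy)oxane (allyl tetrahydropyranyl ether) | C=CCOC1CCCCO1 | starting material
2 | methacrolein | CC(=C)C=O | starting material
3 | (Z)-3-(oxan-2-yloxy)allyllithium | [Li]C/C=C\OC1CCCCO1 | intermediate
4 | [(2Z)-3-(oxan-2-yloxy)prop-2-en-1-yl]bis(isopinocampheyl)borane, isopinocampheyl groups from (−)-α-pinene | C(/C=C\OC1CCCCO1)B([C@H]2C[C@H]3C[C@@H]([C@@H]2C)C3(C)C)[C@H]4C[C@H]5C[C@@H]([C@@H]4C)C5(C)C | intermediate
5 | (3S,4S)-2-methyl-4-(oxan-2-yloxy)hexa-1,5-dien-3-ol (oxanyl epimers) | C=C(C)[C@H](O)[C@@H](OC1CCCCO1)C=C | intermediate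
6 | allyl bromide | C=CCBr | starting material
7 | (3S,4S)-2-methyl-4-(oxan-2-yloxy)-3-(prop-2-en-1-yloxy)hexa-1,5-diene | C=C(C)[C@H](OCC=C)[C@@H](OC1CCCCO1)C=C | intermediate
8 | 7 lithiated at the allyloxy CH2 | C=C(C)[C@H](OC([Li])C=C)[C@@H](OC1CCCCO1)C=C | intermediate
9 | (3S,5E,7S)-5-methyl-7-(oxan-2-yloxy)nona-1,5,8-trien-3-ol | C=C[C@@H](O)C/C(C)=C/[C@@H](OC1CCCCO1)C=C | intermediate
10 | 2,2-dimethoxyacetaldehyde | COC(OC)C=O | starting material
11 | isopropenylmagnesium bromide | CC(=C)[Mg]Br | starting material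
12 | rac-1,1-dimethoxy-3-methylbut-3-en-2-ol | COC(OC)C(O)C(C)=C | intermediate
13 | (2R)-1,1-dimethoxy-3-methylbut-3-en-2-ol | COC(OC)[C@H](O)C(C)=C | intermediate
14 | angelic acid, (2Z)-2-methylbut-2-enoic acid | C/C=C(/C)C(=O)O | starting material
15 | (2Z)-2-methylbut-2-enoic 2,4,6-trichlorobenzoic anhydride | C/C=C(/C)C(=O)OC(=O)c1c(Cl)cc(Cl)cc1Cl | intermediate
16 | (2R)-1,1-dimethoxy-3-methylbut-3-en-2-yl (2Z)-2-methylbut-2-enoate | COC(OC)[C@H](OC(=O)/C(C)=C\C)C(C)=C | intermediate
17 | (2R)-1-chloro-1-methoxy-3-methylbut-3-en-2-yl (2Z)-2-methylbut-2-enoate (C1 epimers) | COC(Cl)[C@H](OC(=O)/C(C)=C\C)C(C)=C | intermediate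
18 | (2R)-1-methoxy-3-methyl-1-{[(3S,5E,7S)-5-methyl-7-(oxan-2-yloxy)nona-1,5,8-trien-3-yl]oxy}but-3-en-2-yl (2Z)-2-methylbut-2-enoate (acetal epimers) | C=C[C@@H](OC(OC)[C@H](OC(=O)/C(C)=C\C)C(C)=C)C/C(C)=C/[C@@H](OC1CCCCO1)C=C | intermediate
19 | (2R)-1-{[(3S,5E,7S)-7-hydroxy-5-methylnona-1,5,8-trien-3-yl]oxy}-1-methoxy-3-methylbut-3-en-2-yl (2Z)-2-methylbut-2-enoate | C=C[C@@H](OC(OC)[C@H](OC(=O)/C(C)=C\C)C(C)=C)C/C(C)=C/[C@@H](O)C=C | intermediate
20 | 2-(bromomethyl)prop-2-enoic acid | OC(=O)C(=C)CBr | starting material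
21 | O-[2-(bromomethyl)prop-2-enoyl]-N,N'-dicyclohexylisourea | C=C(CBr)C(=O)OC(=NC1CCCCC1)NC1CCCCC1 | intermediate
22 | (3S,4E,7S)-7-{[(2R)-1-methoxy-3-methyl-2-{[(2Z)-2-methylbut-2-enoyl]oxy}but-3-en-1-yl]oxy}-5-methylnona-1,4,8-trien-3-yl 2-(bromomethyl)prop-2-enoate | C=C[C@@H](OC(OC)[C@H](OC(=O)/C(C)=C\C)C(C)=C)C/C(C)=C/[C@@H](OC(=O)C(=C)CBr)C=C | intermediate
23 | (5R)-3-(bromomethyl)-5-{(1E)-3-[(2S,5R)-6-methoxy-4-methyl-5-{[(2Z)-2-methylbut-2-enoyl]oxy}-5,6-dihydro-2H-pyran-2-yl]-2-methylprop-1-en-1-yl}furan-2(5H)-one | COC1O[C@@H](C/C(C)=C/[C@H]2OC(=O)C(CBr)=C2)C=C(C)[C@H]1OC(=O)/C(C)=C\C | intermediate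
24 | (5R)-3-(bromomethyl)-5-{(1E)-3-[(2S,5R)-6-hydroxy-4-methyl-5-{[(2Z)-2-methylbut-2-enoyl]oxy}-5,6-dihydro-2H-pyran-2-yl]-2-methylprop-1-en-1-yl}furan-2(5H)-one (lactol anomers) | OC1O[C@@H](C/C(C)=C/[C@H]2OC(=O)C(CBr)=C2)C=C(C)[C@H]1OC(=O)/C(C)=C\C | intermediate
25 | open-chain hydroxy aldehyde form of 24 carrying an allylindium dibromide (CH2InBr2) in place of CH2Br | O=C[C@H](OC(=O)/C(C)=C\C)/C(C)=C\[C@@H](O)C/C(C)=C/[C@H]1OC(=O)C(C[In](Br)Br)=C1 | intermediate
26 | CNP0311662.1, (3aR,4R,5R,6Z,8S,10E,11aR)-4,8-dihydroxy-6,10-dimethyl-3-methylidene-2-oxo-2,3,3a,4,5,8,9,11a-octahydrocyclodeca[b]furan-5-yl (2Z)-2-methylbut-2-enoate | C=C1C(=O)O[C@@H]2/C=C(\C)C[C@H](O)/C=C(/C)[C@@H](OC(=O)/C(C)=C\C)[C@H](O)[C@@H]12 | target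

**Totals**

Total step count: 12. Longest linear sequence: 9 steps (1, 2, 3, 7, 8, 9, 10, 11, 12).

**Steps most likely to fail**

Step 12, the ring-expanding Barbier closure. The risks are oligomerisation, attack through the CH2 terminus of the allyl unit (which would give a twelve-membered isomer), and a C8 epimer if the α-acyloxy stereocentre C9 overrides the chair model. The fallback sets out from 24 and comes back at 26. Pd2(dba)3-catalysed borylation of the allylic bromide with B2pin2 (toluene, 50 °C) gives the isolable pinacol allylboronate of the lactol F1. Heating F1 at 2 mM in toluene (80 °C, optionally Sc(OTf)3 as catalyst) lets the lactol-derived aldehyde undergo an intramolecular allylboration through a tight, closed boron transition state. This has the same stereochemical course but no free organometallic that can be protonated or can oligomerise; aqueous work-up then gives 26.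

Step 3, the [2,3]-Wittig rearrangement. The risks are deprotonation at the wrong allylic position, partial Z alkene and incomplete chirality transfer. The fallback sets out from 5 and comes back at 9. O-Alkylation of 5 with 3-bromo-1-(trimethylsilyl)prop-1-yne (NaH, THF) gives the silylpropargyl ether F2. n-BuLi at −78 °C deprotonates only its propargylic CH2, and the [2,3]-shift, which is more strongly E-selective and transfers chirality in the same sense, gives the silylalkynyl carbinol F3. K2CO3 in MeOH removes the silyl group to give the terminal alkyne F4. Semi-hydrogenation over Pd/CaCO3 poisoned with Pb(OAc)2 and quinoline converts the alkyne into the vinyl group of 9.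

Step 7, the mixed-acetal coupling. The risk is that the neighbouring angelate captures the oxocarbenium ion and the alcohol adds to the acyl carbon, giving an ortho ester instead of the acetal. The fallback sets out from 9 and 17 and comes back at 18. The ortho ester is made on purpose with 2,4,6-collidine in CH2Cl2 and isolated as the 2-alkoxy-1,3-dioxolane ortho ester F5. F5 is then rearranged to the acetal 18 with catalytic HgBr2 in nitromethane at rt, the classical ortho-ester-to-glycoside isomerisation, which is mild enough for the oxanyl ether.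

**Further compounds**

F1 | step 12 | pinacol allylboronate of lactol 24 (CH2Br replaced by CH2B(pin)) | OC1O[C@@H](C/C(C)=C/[C@H]2OC(=O)C(CB3OC(C)(C)C(C)(C)O3)=C2)C=C(C)[C@H]1OC(=O)/C(C)=C\C
F2 | step 3 | (3S,4S)-2-methyl-4-(oxan-2-yloxy)-3-{[3-(trimethylsilyl)prop-2-yn-1-yl]oxy}hexa-1,5-diene | C=C(C)[C@H](OCC#C[Si](C)(C)C)[C@@H](OC1CCCCO1)C=C
F3 | step 3 | (3S,5E,7S)-5-methyl-7-(oxan-2-yloxy)-1-(trimethylsilyl)nona-5,8-dien-1-yn-3-ol | C[Si](C)(C)C#C[C@@H](O)C/C(C)=C/[C@@H](OC1CCCCO1)C=C
F4 | step 3 | (3S,5E,7S)-5-methyl-7-(oxan-2-yloxy)nona-5,8-dien-1-yn-3-ol | C#C[C@@H](O)C/C(C)=C/[C@@H](OC1CCCCO1)C=C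
F5 | step 7 | ortho ester from 9 and 17: (5R)-2-[(2Z)-but-2-en-2-yl]-4-methoxy-5-(prop-1-en-2-yl)-2-{[(3S,5E,7S)-5-methyl-7-(oxan-2-yloxy)nona-1,5,8-trien-3-yl]oxy}-1,3-dioxolane | C=C[C@@H](OC1(/C(C)=C\C)OC(OC)[C@@H](C(C)=C)O1)C/C(C)=C/[C@@H](OC2CCCCO2)C=C
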